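## The problem

The target is a diaryl ether in which ring A and ring B are joined only through one oxygen (C6–O–C1'), and each ring carries a free hydroxyl ortho to that bridge (C1 on ring A, C6' on ring B). There is no stereocenter and no ring to build beyond the two benzenes, so the whole task is regiochemical: five C–Br bonds in the right places on two very similar rings. Four bromines sit where a phenol puts them: C2 and C4 are ortho and para to the C1 hydroxyl, and C5' and C3' are ortho and para to the C6' hydroxyl. The fifth, at C4', is meta to its hydroxyl, flanked by two bromines and para to the bridging oxygen. Position C3 on ring A has the same relationship to the bridge and must stay C–H, so bromination of the parent bisphenol cannot tell C4' from C3. The aryl bromides would not survive catalytic hydrogenation or metalation, so every reduction has to come before bromine is introduced, and the electron-rich phenol and aminophenol intermediates are open to oxidation. The enabling feature is that C4' is ortho to both C3' and C5' and para to C1', so a nitrogen placed there can act three times: as a nitro group it activates C1' for ether formation, as an amine it directs bromine to C3' and C5' together with the C6' hydroxyl, and as a diazonium group it is exchanged for the bromine that no oxygen can place.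

## Retrosynthesis

**Target 9 to amine 7 (through diazonium salt 8).** The C4'–Br bond is cut and replaced by C–N. This is the only bromine without a hydroxyl ortho or para to it, and removing it leaves a molecule in which every remaining bromine is explained by a donor group. Cutting the C3' or C5' bromine instead would leave the meta bromine still to be installed. Compound 7, 3-amino-2,4-dibromo-6-(3,5-dibromo-2-hydroxyphenoxy)phenol, differs from 9 by one atom. The forward step must diazotise a weakly basic aniline flanked by two bromines and deliver bromide from copper without disturbing two free phenols.

**Amine 7 to aminobisphenol 6.** Four C–Br bonds (C2, C4, C3', C5') are cut in one stroke, leaving 5-amino-2-(2-hydroxyphenoxy)phenol 6, which has no halogen. Brominating the building blocks before the ether is made would put deactivated, hindered partners into the coupling and would rule out catalytic hydrogenation of the nitro group. Taking all four off at once gives a precursor in which the amine and the two hydroxyls point to exactly those four carbons. The forward reaction must place four bromines, leave C3, C5 and C2' alone, stop at four and not oxidise the substrate.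

**Aminobisphenol 6 to nitrobisphenol 5 to dimethyl ether 3 (through boron ester 4).** No skeletal bond is cut; the amine is traced to a nitro group and the two hydroxyls to methyl ethers. The nitro group is what the next disconnection needs, and the methyl ethers keep the two catechol-type oxygens distinct while the bridge is made. The forward steps must cleave two O–CH3 bonds without touching the diaryl ether, and reduce the nitro group while the molecule is still halogen-free.

**Dimethyl ether 3 to guaiacol 1 and fluoronitroarene 2.** The C1'–O bond is cut on the ring B side, because C1' is para to the nitrogen at C4' and an aryl fluoride there is a good SNAr electrophile. Cutting the C6–O bond would require an activated ring A electrophile that the target offers no handle for, or a copper coupling. Both fragments are commodity chemicals, and the forward step is a phenoxide displacing fluoride para to a nitro group.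

## Roads not taken

**Alternative 1:** Ring B is taken apart at C1'–C2' and C4'–C5'. In the forward direction the enolate of the aryloxyacetoacetate A2, ethyl 2-(3,5-dibromo-2-methoxyphenoxy)-3-oxobutanoate, would add to ethyl acrylate A3 in a Michael reaction, and the methyl ketone enolate would then close a six-membered ring by Claisen condensation on the new ester, giving dione A1.
- Merits: the ring A bromines arrive fixed in the building block A2, so there is no regiochemical question on ring A. In that respect it is better than the chosen plan, and it avoids aniline and diazonium chemistry.
- Weak points: A1 is far from the target. The ester at the quaternary C1' has to be removed, the ring has to be oxidised to a benzene without expelling the aryloxide (its loss would aromatise the ring directly and destroy the ether), and the C4' carbonyl oxygen has to be exchanged for bromine on an unsymmetrical 1,3-dione in which either carbonyl can react. Neither A2 nor A3 brings any ring B bromine, so C3' and C5' still need bromine afterwards.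
- Comparison: the chosen plan answers with five steps that all run on aromatic substrates, and with an exchange at C4' (nitrogen for bromine) whose position is never in doubt. The price is that ring A selectivity must be won in the bromination itself.

**Alternative 2:** Ring A is taken apart at C1–C2 and C5–C6. The pyrone A5, 3,5-dibromo-2-pyrone, would react as the diene with the aryloxy-substituted bis(trimethylsilyl) ketene acetal A6; decarboxylative cycloreversion and loss of one silyloxy group would then give the aryl silyl ether A4.
- Merits: the step is convergent, and A5 fixes the C2 and C4 bromines and the C1 oxygen of ring A beyond doubt. This is cleaner than any electrophilic bromination of ring A.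
- Weak points: the aryl group in A6 must already carry bromine at C3', C4' and C5', so the hard bromine is moved into a starting material and not solved. A5 has to be prepared. The hindered, trisubstituted ketene acetal A6 needs heat for the cycloaddition, and two deprotections follow A4.
- Comparison: the longest sequence would be clearly longer than five steps. The chosen plan has to accept a selectivity question on ring A, which it meets with the weak donor character of the bridging oxygen and with a fallback that pre-installs the ring A bromines.

**Alternative 3:** Both phenolic C–O bonds (C1–O and C6'–O) are cut back to formyl groups. A peracid would convert dialdehyde A8 into bis-formate A7 by twofold aryl migration (Dakin or Baeyer–Villiger type), and hydrolysis of A7 would give the target.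
- Merits: the formyl groups would activate the SNAr that makes the ether, both hydroxyls appear in one operation at the end, and no phenol protection is needed.
- Weak points: both migrating rings of A8 are electron-poor. Ring B carries three bromines and its formyl group is flanked on both sides, and the only ortho donor on each ring is the weakly donating bridging oxygen. Hydride migration in place of aryl migration, which would leave the carbon on the ring as a carboxyl group, is therefore the likely course on at least one ring. A8 also requires a benzaldehyde with three adjacent bromines, so the C4' problem is again pushed into a building block.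
- Comparison: the oxidation is sound on a single ring that has a methoxy group ortho to the aldehyde, and the fallback for step 4 uses it in that form. The chosen plan does not depend on a double migration and reaches the C4' bromine by a route that no building block has to provide.

Key step: step 4

Assumption: ring A is the dibrominated ring (C1 hydroxyl, C2 and C4 bromine, C6 ether oxygen) and ring B the tribrominated ring (C1' ether oxygen, C3' to C5' bromine, C6' hydroxyl); compounds 1 and 2 are taken as purchasable.

## Route

Step 1
Reactants: 1 guaiacol (2-methoxyphenol); 2 1-fluoro-2-methoxy-4-nitrobenzene
Product: 3 2-methoxy-1-(2-methoxyphenoxy)-4-nitrobenzene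
Conditions: K2CO3 (1.5 equiv), DMF, 80 °C
Reagents that add atoms: none
Why: Nucleophilic aromatic substitution (SNAr): the potassium phenoxide of 1 adds at the fluorine-bearing carbon of 2, which is para to the nitro group, and fluoride leaves from the anionic σ-adduct; the two ortho methoxy groups slow the reaction but offer no other pathway.

Step 2
Reactants: 3 2-methoxy-1-(2-methoxyphenoxy)-4-nitrobenzene
Product: 5 2-(2-hydroxyphenoxy)-5-nitrophenol, via bis(dibromoboryl) ether 4 (not isolated)
Conditions: BBr3 (3 equiv), CH2Cl2, −78 °C to rt; then H2O, 0 °C
Reagents that add atoms: boron tribromide, BrB(Br)Br (its boron and bromine are held only in 4 and leave on hydrolysis; 5 keeps none of them)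
Why: Lewis acid cleavage of aryl methyl ethers: BBr3 coordinates each methoxy oxygen and bromide attacks the methyl carbon (SN2), giving the aryloxydibromoborane 4, which water hydrolyses. The diaryl ether offers no sp3 carbon for bromide and the nitro group is inert to BBr3.

Step 3
Reactants: 5 2-(2-hydroxyphenoxy)-5-nitrophenol
Product: 6 5-amino-2-(2-hydroxyphenoxy)phenol
Conditions: H2 (1 atm), 10% Pd/C, MeOH, rt; filtered and concentrated under argon
Reagents that add atoms: none
Why: Catalytic hydrogenation of an aromatic nitro group; the substrate has no halogen, benzyl group or alkene, so nothing else is reducible. The electron-rich amine is handled under argon and used at once.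

Step 4
Reactants: 6 5-amino-2-(2-hydroxyphenoxy)phenol
Product: 7 3-amino-2,4-dibromo-6-(3,5-dibromo-2-hydroxyphenoxy)phenol
Conditions: Br2 (4.05 equiv, slow addition), NaOAc (4.5 equiv), AcOH, 15 °C to rt, dark
Reagents that add atoms: bromine, BrBr
Why: Each C–Br bond forms by electrophilic aromatic substitution, Br2 attacking the arene to give an arenium ion that loses its proton to acetate; the closest known reaction type is the exhaustive ortho/para bromination of 3-aminophenols and of 2-alkoxyphenols. No ring closes and no stereocenter is formed. Ring B should react first, because C3' and C5' are each ortho to the C4' amine and para or ortho to the C6' hydroxyl, so both donors stabilise the same arenium ions, whereas C2' is meta to both and is activated only by the bridging oxygen. Ring A should then take bromine para (C4) and ortho (C2) to the C1 hydroxyl. The step needs three selectivities: C3, C5 and C2' must stay C–H, the count must stop at four, and the substrate must not be oxidised. The first is secured because the bridging oxygen shares its lone pairs between two arenes and is a much weaker donor than a hydroxyl, and because C3, C5 and C2' each end up next to bromine once the activated positions are filled. The second is secured by the bromine charge and by the deactivation of each ring after two substitutions. The third rests on the amine being meta to the hydroxyl and para only to an ether oxygen, so no quinone imine can form without loss of the aryloxy group; the acetate buffer removes HBr, keeping the amine unprotonated and ortho/para-directing.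

Step 5
Reactants: 7 3-amino-2,4-dibromo-6-(3,5-dibromo-2-hydroxyphenoxy)phenol
Product: 9 2,3,4-tribromo-6-(3,5-dibromo-2-hydroxyphenoxy)phenol, via diazonium hydrogen sulfate 8 (not isolated)
Conditions: NaNO2 (1.2 equiv), conc. H2SO4–AcOH, 0–10 °C; then added to CuBr (0.3 equiv), 48% aq HBr, 60 °C
Reagents that add atoms: hydrogen bromide, Br (supplies the C4' bromine of 9); sodium nitrite, [Na+].[O-]N=O (supplies the second nitrogen of 8 only, lost as dinitrogen); sulfuric acid, OS(=O)(=O)O (counter-ion of 8 only)
Why: Sandmeyer bromination: nitrosylsulfuric acid, formed from NaNO2 in H2SO4, diazotises the weakly basic 2,6-dibromoaniline, and CuBr (monovalent copper) reduces diazonium 8 to an aryl radical that takes bromine from the CuBr2 (divalent copper) so formed, with loss of N2. The C6' hydroxyl is meta to the diazonium group, so no quinone diazide can form; the ortho and para positions of both phenols are blocked against azo coupling, and bromide as the only halide makes any exchange at C3' or C5' degenerate.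

## Compound list

1 | guaiacol (2-methoxyphenol) | COc1ccccc1O | starting material
2 | 1-fluoro-2-methoxy-4-nitrobenzene | COc1cc([N+](=O)[O-])ccc1F | starting material
3 | 2-methoxy-1-(2-methoxyphenoxy)-4-nitrobenzene | COc1ccccc1Oc1ccc([N+](=O)[O-])cc1OC | intermediate
4 | dibromo[2-(2-dibromoboryloxyphenoxy)-5-nitrophenoxy]borane | BrB(Br)Oc1ccccc1Oc1ccc([N+](=O)[O-])cc1OB(Br)Br | intermediate (not isolated)
5 | 2-(2-hydroxyphenoxy)-5-nitrophenol | Oc1ccccc1Oc1ccc([N+](=O)[O-])cc1O | intermediate
6 | 5-amino-2-(2-hydroxyphenoxy)phenol | Nc1ccc(Oc2ccccc2O)c(O)c1 | intermediate
7 | 3-amino-2,4-dibromo-6-(3,5-dibromo-2-hydroxyphenoxy)phenol | Nc1c(Br)cc(Oc2cc(Br)cc(Br)c2O)c(O)c1Br | intermediate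
8 | 2,6-dibromo-4-(3,5-dibromo-2-hydroxyphenoxy)-3-hydroxybenzenediazonium hydrogen sulfate | N#[N+]c1c(Br)cc(Oc2cc(Br)cc(Br)c2O)c(O)c1Br.OS(=O)(=O)[O-] | intermediate (not isolated)
9 | 2,3,4-tribromo-6-(3,5-dibromo-2-hydroxyphenoxy)phenol | Oc1c(Br)cc(Br)cc1Oc1cc(Br)c(Br)c(Br)c1O | target

## Step count and risks

Total steps: 5. Longest linear sequence: 5 (from 1 and 2 to 9).

**Step 4 (key step).** Two processes are the most likely to go wrong.
- Misdirection on ring A: the second bromination may go to C3, para to the bridging oxygen, in competition with C2, or a fifth bromine may enter at C3 or C5.
- Oxidative degradation of the electron-rich aminophenol by Br2 before substitution is complete.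

The fallback takes the two ring A bromines out of the key step and halves the bromine load on the amine. It sets out from 2 and returns at 7. Purchased 3,5-dibromo-2-hydroxybenzaldehyde F1 would be O-methylated (MeI, K2CO3, DMF) to 3,5-dibromo-2-methoxybenzaldehyde F2. Baeyer–Villiger oxidation of F2 with mCPBA would give 3,5-dibromo-2-methoxyphenyl formate F3, and methanolysis (K2CO3, MeOH) would free 3,5-dibromo-2-methoxyphenol F4. SNAr of F4 on 2 (K2CO3, DMF) would give 1,5-dibromo-2-methoxy-3-(2-methoxy-4-nitrophenoxy)benzene F5, and BBr3 would unmask 2,4-dibromo-6-(2-hydroxy-4-nitrophenoxy)phenol F6. Iron powder with NH4Cl in aqueous ethanol, chosen because hydrogenation over palladium would remove bromine, would give 5-amino-2-(3,5-dibromo-2-hydroxyphenoxy)phenol F7. Two equivalents of Br2 (NaOAc, AcOH) would then brominate only C3' and C5', the positions activated by both amine and hydroxyl, and give 7.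

**Step 5.** Three processes threaten this step: incomplete diazotisation of the hindered, weakly basic amine; attack of the nitrosating agent on the free phenol rings (ipso nitrosation or oxidation); and capture of the aryl cation or radical by water or hydrogen in place of bromide. The fallback masks the phenols and moves the reaction into an organic medium. It sets out from 7 and returns at 9. Methylation of both hydroxyls (MeI, K2CO3, acetone; the dibromoaniline nitrogen is too hindered and too weakly nucleophilic to compete) would give 2,6-dibromo-4-(3,5-dibromo-2-methoxyphenoxy)-3-methoxyaniline F8. One-pot diazotisation and bromination with tert-butyl nitrite and CuBr2 in MeCN would give 1,2,3-tribromo-5-(3,5-dibromo-2-methoxyphenoxy)-4-methoxybenzene F9, and BBr3 in CH2Cl2 would cleave both methyl ethers to 9.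

**Step 3.** The reduction itself is safe; the risk is air oxidation of the free aminophenol during removal of the catalyst and concentration. The fallback changes the order of events so that the amine is released under acid. It sets out from 3 and returns at 6. Hydrogenation of 3 (H2, Pd/C) would give the stable 3-methoxy-4-(2-methoxyphenoxy)aniline F10. BBr3 (4 equiv, one being held by the amine) and an acidic work-up would give 3-hydroxy-4-(2-hydroxyphenoxy)anilinium bromide F11, which can be stored. One extra equivalent of NaOAc in the bromination flask would release 6 directly into step 4.

## Further compounds

F1 | step 4 | 3,5-dibromo-2-hydroxybenzaldehyde (purchased) | O=Cc1cc(Br)cc(Br)c1O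
F2 | step 4 | 3,5-dibromo-2-methoxybenzaldehyde | COc1c(Br)cc(Br)cc1C=O
F3 | step 4 | 3,5-dibromo-2-methoxyphenyl formate | COc1c(Br)cc(Br)cc1OC=O
F4 | step 4 | 3,5-dibromo-2-methoxyphenol | COc1c(Br)cc(Br)cc1O
F5 | step 4 | 1,5-dibromo-2-methoxy-3-(2-methoxy-4-nitrophenoxy)benzene | COc1c(Br)cc(Br)cc1Oc1ccc([N+](=O)[O-])cc1OC
F6 | step 4 | 2,4-dibromo-6-(2-hydroxy-4-nitrophenoxy)phenol | Oc1c(Br)cc(Br)cc1Oc1ccc([N+](=O)[O-])cc1O
F7 | step 4 | 5-amino-2-(3,5-dibromo-2-hydroxyphenoxy)phenol | Nc1ccc(Oc2cc(Br)cc(Br)c2O)c(O)c1
F8 | step 5 | 2,6-dibromo-4-(3,5-dibromo-2-methoxyphenoxy)-3-methoxyaniline | Nc1c(Br)cc(Oc2cc(Br)cc(Br)c2OC)c(OC)c1Br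
F9 | step 5 | 1,2,3-tribromo-5-(3,5-dibromo-2-methoxyphenoxy)-4-methoxybenzene | COc1c(Br)cc(Br)cc1Oc1cc(Br)c(Br)c(Br)c1OC
F10 | step 3 | 3-methoxy-4-(2-methoxyphenoxy)aniline | COc1ccccc1Oc1ccc(N)cc1OC
F11 | step 3 | 3-hydroxy-4-(2-hydroxyphenoxy)anilinium bromide | [NH3+]c1ccc(Oc2ccccc2O)c(O)c1.[Br-]
A1 | alternative 1 | ethyl 1-(3,5-dibromo-2-methoxyphenoxy)-2,4-dioxocyclohexane-1-carboxylate (racemic) | CCOC(=O)C1(Oc2cc(Br)cc(Br)c2OC)CCC(=O)CC1=O
A2 | alternative 1 | ethyl 2-(3,5-dibromo-2-methoxyphenoxy)-3-oxobutanoate (racemic) | CCOC(=O)C(Oc1cc(Br)cc(Br)c1OC)C(C)=O
A3 | alternative 1 | ethyl acrylate | C=CC(=O)OCC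
A4 | alternative 2 | [2,4-dibromo-6-(3,4,5-tribromo-2-methoxyphenoxy)phenoxy]trimethylsilane | COc1c(Oc2cc(Br)cc(Br)c2O[Si](C)(C)C)cc(Br)c(Br)c1Br
A5 | alternative 2 | 3,5-dibromo-2H-pyran-2-one | O=c1occ(Br)cc1Br
A6 | alternative 2 | 2-(3,4,5-tribromo-2-methoxyphenoxy)-1,1-bis(trimethylsilyloxy)ethene | COc1c(OC=C(O[Si](C)(C)C)O[Si](C)(C)C)cc(Br)c(Br)c1Br
A7 | alternative 3 | 2,4-dibromo-6-(3,4,5-tribromo-2-formyloxyphenoxy)phenyl formate | O=COc1c(Br)cc(Br)cc1Oc1cc(Br)c(Br)c(Br)c1OC=O
A8 | alternative 3 | 2,3,4-tribromo-6-(3,5-dibromo-2-formylphenoxy)benzaldehyde | O=Cc1c(Br)cc(Br)cc1Oc1cc(Br)c(Br)c(Br)c1C=O
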